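## The problem

The target is a linear trimer of phloroglucinol units. Ring A, a 2,4,6-trihydroxyphenyl group, is joined through oxygen to C1 of ring B, and C4 of ring B is joined through oxygen to C1 of ring C, which carries bromine at C4 between two hydroxyls. There is no stereocentre, so the difficulty is purely regiochemical: ten oxygens and one bromine must be placed on three rings of nearly identical electronic character. Both diaryl ether bonds are crowded. The ring A carbon of the A–B ether has two ortho oxygens, and so has C4 of ring B in the B–C ether, and none of the rings is activated for substitution by a phenoxide. The seven free hydroxyls make the final compound an easily oxidised polyphenol, so they must stay masked until the last step. The masks must come off without loss of the aryl bromide, which excludes hydrogenolysis and dissolving metals. The bromine cannot be introduced late, because C3 and C5 of ring A would compete with ring C for an electrophile; it must arrive with ring C. The feature that opens a ring-forming route is ring B. Its oxygens at C1 and C4 are para, and C4 is flanked by oxygens at C3 and C5. This is the 4-alkoxyphenol pattern of a chromium carbene benzannulation in which the carbene carbon (C1) already carries the ring A oxygen, a carbonyl ligand becomes C4, an oxygenated alkyne supplies C2–C3 and an oxygenated vinyl group supplies C5–C6.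

## Retrosynthesis

**Target 16 to the protected trimer 15.** The seven alkyl–oxygen bonds (five methyl, two ethyl) are cut first, so that the free polyphenol exists only at the end. Simple alkyl ethers are preferred to benzyl ethers, whose hydrogenolytic removal would endanger the C–Br bond, and to silyl or acyl groups, which would not survive the organolithium, acylating and copper/base steps. The two ethyl groups on ring B are what the key step delivers from purchasable two-carbon building blocks. The forward step must dealkylate exhaustively without cleaving either diaryl ether or the aryl bromide.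

**15 to phenol 11 and aryl iodide 14.** The B–C ether is cut between the oxygen on C4 of ring B and C1 of ring C. The side of the cut is dictated by the key step, which leaves C4 of ring B as a free hydroxyl, so ring C must be the electrophile. Making this bond after ring B is built keeps the bromine away from all organometallic chemistry. An aryne version would need an ortho-silylaryl triflate carrying the bromine, which costs more steps than the rest of the route. An oxidative copper coupling of a boronic acid would expose the hydroquinone monoether 11 to an oxidant. A copper-catalysed coupling of an iodide under inert, basic conditions avoids both. The forward reaction must accept a phenol with two ortho alkoxy groups and must take the iodide in the presence of the bromide; in 14 the bromide is shielded by two methoxy groups.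

**14 to 2-bromo-1,3-dimethoxybenzene 12.** The C5–I bond is cut. Electrophilic halogenation of 12 would go to C4, ortho and para to the methoxy groups. The cut is therefore useful only with a sterically governed C–H borylation (through boronate 13), which selects C5 as the only C–H bond without an ortho substituent. One purchasable arene then supplies ring C with bromine and both oxygens in place.

**11 to carbene complex 8 and ethoxyacetylene 9 (key disconnection).** Ring B is taken apart at C1–C2, C3–C4 and C4–C5. This leaves the carbene carbon with its vinyl group (C1, C6, C5) in 8, the two carbons of 9 (C2, C3) and one carbonyl ligand of 8 (C4 with its oxygen). A stepwise decoration of a preformed benzene would have to place four oxygens on ring B and then still form the hindered ether to ring A. This cut sets every substituent of ring B as the ring closes, with the ring A oxygen already on C1. The forward reaction must insert the alkyne with its ethoxy-bearing carbon next to the carbonyl-derived carbon and must proceed through CO insertion instead of stopping at the inserted carbene.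

**8 to acylate 5 and 2,4,6-trimethoxyphenol 6.** The bond between the carbene carbon and the ring A oxygen is cut, by way of the acetoxycarbene 7. This is the point of the plan: the hindered A–B ether is made by addition–elimination at a planar, strongly electrophilic carbene carbon instead of by substitution or coupling at an arene carbon flanked by two oxygens. The forward reaction needs the doubly ortho-substituted phenol to attack the carbene carbon in preference to the acetyl carbon.

**5 to (Z)-1-bromo-2-ethoxyethene 1 and chromium hexacarbonyl 2.** The C1–C6 bond is cut, which is the classical carbene synthesis from an organolithium (vinyllithium 3, lithium acylate 4) and a metal carbonyl. All six carbons of ring B then come from three purchasable compounds: 1, 2 and 9.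

## Roads not taken

**Alternative 1:** The three C–O bonds of ring A at C1, C3 and C5 are cut and the hydroxyls are traced to formyl groups.
- Forward key step: peracid oxidation of the tricarbaldehyde A1, with three Baeyer–Villiger-type (Dakin) oxygen insertions, gives the triformate A2. Methanolysis would then free the three ring A hydroxyls.
- Merits: A1 would come from the phenol A3 and 2-fluorobenzene-1,3,5-tricarbaldehyde A4 by nucleophilic aromatic substitution, with the leaving group activated by two ortho and one para formyl group. As a way to the doubly ortho-substituted A–B ether this is more reliable than the carbene substitution of the chosen plan, and it needs no stoichiometric metal.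
- Weak points: the first insertion must occur on a ring still carrying two formyl groups, where aryl migration is poor and hydride migration to carboxylic acids competes. The peracid also meets two electron-rich polyalkoxy rings (B and C). A3 is itself a hydroquinone monoether with a fully oxygenated ring B and a hindered B–C ether, which is most of the original problem, and this strategy offers no solution for it.
- Comparison: this road is better at the A–B ether. The chosen plan sets against that the construction of ring B with all four oxygens in one step from small pieces, so that A3 is never needed.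

**Alternative 2:** Ring A is cut at its C2–C3 bond and unfolded into the polyketide-like chain A5.
- Forward key step: base forms the carbanion between the C5 ketone and the C7 ester of A5, which attacks the C1 ester carbonyl (Claisen condensation, six-membered ring). Enolisation gives the phloroglucinol carboxylate A6; hydrolysis and decarboxylation would remove the ester.
- Merits: the A–B ether oxygen is attached at an sp3 carbon by alkylation of A3, the easiest ether formation of all four plans. The chemistry is classical and metal-free, and ring A appears with free hydroxyls.
- Weak points: A5 is a 1,3,5-tricarbonyl chain with two esters and several cyclisation modes. An enol oxygen can lactonise to a 4-hydroxypyranone, and the C2 carbanion can attack the C7 ester to give a ring that cannot aromatise. The chain takes several steps to assemble, a decarboxylation is added, and A3 must again be made first. Only one ring bond is formed, against three in the chosen plan.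
- Comparison: this road is as good or better in the reliability of its individual reactions. The chosen plan sets against it the direct access to ring B and the avoidance of A3.

**Alternative 3:** Ring B is again the ring that is built, but it is cut at only the two bonds that join the alkyne carbons to a four-carbon unit. This leads to the racemic cyclobutenone A7, which carries the ring C oxygen on its sp3 carbon, and the ethynyl ether A8 of ring A.
- Forward key step: on heating, A7 opens to a vinylketene. A [2+2] cycloaddition with A8, four-electron ring opening and six-electron closure give the phenol A9; only dealkylation would follow.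
- Merits: in convergence this is the best of the four plans. Both diaryl ethers are in place before the ring forms, no metal is needed, and ynol ethers are the classical partners of this benzannulation, whereas in the chosen plan the ynol ether is the untested partner.
- Weak points: both components. A7 is an α-aryloxy cyclobutenone with an acidic sp3 C–H between a carbonyl and a vinylogous ester; no short, precedented route to this substitution pattern is evident, and its aryloxy group must survive the thermolysis. A8 is an aryl ynol ether of a hindered phenol. It is less nucleophilic towards ketenes than alkyl or silyl ynol ethers and is reachable only by a multistep elimination sequence from the phenol.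
- Comparison: this road is better in convergence and in precedent for the alkyne class. The chosen plan sets against it that every component of its key step is purchasable or two steps from purchasable compounds, and that ring C with its bromine is attached afterwards by a coupling that can be tested separately.

Key step: step 3

Remark on the chemistry: compounds 1, 2, 6, 9 (as a hexane solution) and 12 are taken as purchasable. The enol ether of 5, 7 and 8 is drawn Z as formed; Z/E equilibration of this push–pull alkene is possible and immaterial, because that carbon becomes aromatic C5.

## Route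

Step 1
Reactants: 1 (Z)-1-bromo-2-ethoxyethene; 2 chromium hexacarbonyl Cr(CO)6
Product: 5 tetramethylammonium pentacarbonyl[(Z)-3-ethoxy-1-oxidoprop-2-en-1-ylidene]chromate, via (Z)-2-ethoxyvinyllithium 3 (not isolated), via lithium acylate 4 (not isolated)
Conditions: n-BuLi, Et2O, −78 °C; Cr(CO)6, THF, −78 to 0 °C; Me4NBr, H2O, 0 °C
Reagents that add atoms: tetramethylammonium bromide, C[N+](C)(C)C.[Br-]
Why: Bromine–lithium exchange on the Z bromide proceeds with retention and gives the oxygen-chelated (Z)-2-ethoxyvinyllithium, which adds to a carbonyl ligand of Cr(CO)6 as in the Fischer carbene synthesis. Cation exchange should give the acylate as a stable salt that can be handled in air.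

Step 2
Reactants: 5 tetramethylammonium pentacarbonyl[(Z)-3-ethoxy-1-oxidoprop-2-en-1-ylidene]chromate; 6 2,4,6-trimethoxyphenol
Product: 8 pentacarbonyl[(Z)-3-ethoxy-1-(2,4,6-trimethoxyphenoxy)prop-2-en-1-ylidene]chromium, via acetoxycarbene complex 7 (not isolated)
Conditions: AcBr, CH2Cl2, −40 °C; then 6, −40 to 0 °C
Reagents that add atoms: none
Why: O-Acetylation of the acylate gives an acyloxycarbene whose carbene carbon reacts like a mixed anhydride, and the phenol displaces acetate by addition–elimination (alcoholysis of acyloxycarbene complexes, the established route to aryloxycarbene complexes). The 2-ethoxyvinyl donor tempers the high electrophilicity of an aryloxycarbene, so 8 should be isolable; the known competitor is acyl transfer to the phenol.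

Step 3
Reactants: 8 pentacarbonyl[(Z)-3-ethoxy-1-(2,4,6-trimethoxyphenoxy)prop-2-en-1-ylidene]chromium; 9 ethoxyacetylene
Product: 11 2,6-diethoxy-4-(2,4,6-trimethoxyphenoxy)phenol, via tricarbonylchromium arene complex 10 (not isolated)
Conditions: 9 (3 equiv), THF (0.05 M), 55 °C, sealed vessel, argon; then air, MeCN, rt
Reagents that add atoms: none
Why: Proposed new method: a Dötz benzannulation that pairs an aryloxy(2-alkoxyvinyl)carbene complex of zerovalent chromium with an ynol ether has not been shown; the closest known reaction type is the benzannulation of alkenyl(aryloxy)carbene complexes with ordinary alkynes to 4-aryloxyphenols, supported by the known insertion of alkoxyacetylenes into metal–carbene bonds. Thermal loss of one CO from 8 frees a site, 9 inserts into the Cr=C bond with its CH carbon bonding to the carbene carbon (C1–C2), CO insertion at the new ethoxy-bearing carbene carbon gives a chromium-bound dienylketene (C3–C4), and the ketene carbon closes onto the ethoxyvinyl terminus (C4–C5). Ring B, the only ring formed, is closed by this six-electron disrotatory electrocyclisation of the dienylketene to a cyclohexadienone, which enolises to the phenol bound to Cr(CO)3 (10); air in MeCN then releases 11. The one selectivity needed is the orientation of the alkyne, and it is secured twice: hydrogen is the smaller substituent and ends next to C1, and the nucleophilic β-carbon of the ynol ether is the one that attacks the electrophilic carbene carbon, so the ethoxy group arrives at C3 next to the carbonyl-derived C4. Should the ynol ether insert before CO is lost, the dienyl(ethoxy)carbene formed is of the type known to cyclise with CO insertion to ortho-alkoxyphenols and leads to the same 11. The β-ethoxy donor makes 8 a push–pull carbene, which stabilises the aryloxy complex but slows CO loss, hence 55 °C with excess 9, well below the temperature at which 9 fragments to ketene. No stereocentre is formed, and the enol ether geometry of 8 disappears on aromatisation.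

Step 4
Reactants: 12 2-bromo-1,3-dimethoxybenzene
Product: 14 2-bromo-5-iodo-1,3-dimethoxybenzene, via aryl pinacolboronate 13 (not isolated)
Conditions: B2pin2, [Ir(OMe)(cod)]2 (cat.), 4,4'-di-tert-butyl-2,2'-bipyridine, THF, 80 °C; then CuI (cat.), 1,10-phenanthroline, KI, MeOH/H2O, air, 80 °C
Reagents that add atoms: potassium iodide, [K+].[I-]
Why: Iridium-catalysed C–H borylation is sterically controlled and reaches only C5, the one C–H bond with no ortho substituent, and it leaves the C–Br bond alone. Copper-mediated iododeboronation in the same pot then gives the iodide (sterically controlled meta-halogenation of 1,2,3-trisubstituted arenes).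

Step 5
Reactants: 11 2,6-diethoxy-4-(2,4,6-trimethoxyphenoxy)phenol; 14 2-bromo-5-iodo-1,3-dimethoxybenzene
Product: 15 2-bromo-5-[2,6-diethoxy-4-(2,4,6-trimethoxyphenoxy)phenoxy]-1,3-dimethoxybenzene
Conditions: CuI (10 mol %), picolinic acid (20 mol %), K3PO4, DMSO, 90 °C, argon
Reagents that add atoms: none
Why: Ullmann-type diaryl ether synthesis with the CuI/picolinic acid system, which is suited to phenols with two ortho substituents. The unhindered C–I bond reacts, while the C–Br bond is less reactive and shielded by two methoxy groups. Oxygen-free basic conditions avoid oxidation of the hydroquinone monoether 11.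

Step 6
Reactants: 15 2-bromo-5-[2,6-diethoxy-4-(2,4,6-trimethoxyphenoxy)phenoxy]-1,3-dimethoxybenzene
Product: 16 2-[4-(4-bromo-3,5-dihydroxyphenoxy)-3,5-dihydroxyphenoxy]benzene-1,3,5-triol
Conditions: BBr3 (12 equiv), CH2Cl2, −78 °C to rt, argon; then H2O, 0 °C
Reagents that add atoms: none
Why: Lewis acid cleavage of aryl methyl and ethyl ethers by BBr3 (bromide attacks the alkyl carbon of the O–B adduct). Diaryl ether C–O bonds and the aryl bromide are inert to the reagent, and the excess covers seven alkoxy groups and two bridging oxygens.

## Compound list

1 | (Z)-1-bromo-2-ethoxyethene | CCO/C=C\Br | starting material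
2 | chromium hexacarbonyl Cr(CO)6 | O=C=[Cr](=C=O)(=C=O)(=C=O)(=C=O)=C=O | starting material
3 | (Z)-2-ethoxyvinyllithium | CCO/C=C\[Li] | intermediate (not isolated)
4 | lithium pentacarbonyl[(Z)-3-ethoxy-1-oxidoprop-2-en-1-ylidene]chromate | [Li+].CCO/C=C\C([O-])=[Cr](=C=O)(=C=O)(=C=O)(=C=O)=C=O | intermediate (not isolated)
5 | tetramethylammonium pentacarbonyl[(Z)-3-ethoxy-1-oxidoprop-2-en-1-ylidene]chromate | C[N+](C)(C)C.CCO/C=C\C([O-])=[Cr](=C=O)(=C=O)(=C=O)(=C=O)=C=O | intermediate
6 | 2,4,6-trimethoxyphenol | COc1cc(OC)c(O)c(OC)c1 | starting material
7 | pentacarbonyl[(Z)-1-acetoxy-3-ethoxyprop-2-en-1-ylidene]chromium | CCO/C=C\C(OC(C)=O)=[Cr](=C=O)(=C=O)(=C=O)(=C=O)=C=O | intermediate (not isolated)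
8 | pentacarbonyl[(Z)-3-ethoxy-1-(2,4,6-trimethoxyphenoxy)prop-2-en-1-ylidene]chromium | CCO/C=C\C(Oc1c(OC)cc(OC)cc1OC)=[Cr](=C=O)(=C=O)(=C=O)(=C=O)=C=O | intermediate
9 | ethoxyacetylene | CCOC#C | starting material
10 | tricarbonyl[η6-2,6-diethoxy-4-(2,4,6-trimethoxyphenoxy)phenol]chromium, ring B bound to Cr(CO)3 (SMILES written as arene plus Cr(CO)3 fragment) | CCOc1cc(Oc2c(OC)cc(OC)cc2OC)cc(OCC)c1O.O=C=[Cr](=C=O)=C=O | intermediate (not isolated)
11 | 2,6-diethoxy-4-(2,4,6-trimethoxyphenoxy)phenol | CCOc1cc(Oc2c(OC)cc(OC)cc2OC)cc(OCC)c1O | intermediate
12 | 2-bromo-1,3-dimethoxybenzene | COc1cccc(OC)c1Br | starting material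
13 | 2-(4-bromo-3,5-dimethoxyphenyl)-4,4,5,5-tetramethyl-1,3,2-dioxaborolane | COc1cc(B2OC(C)(C)C(C)(C)O2)cc(OC)c1Br | intermediate (not isolated)
14 | 2-bromo-5-iodo-1,3-dimethoxybenzene | COc1cc(I)cc(OC)c1Br | intermediate
15 | 2-bromo-5-[2,6-diethoxy-4-(2,4,6-trimethoxyphenoxy)phenoxy]-1,3-dimethoxybenzene | CCOc1cc(Oc2c(OC)cc(OC)cc2OC)cc(OCC)c1Oc1cc(OC)c(Br)c(OC)c1 | intermediate
16 | 2-[4-(4-bromo-3,5-dihydroxyphenoxy)-3,5-dihydroxyphenoxy]benzene-1,3,5-triol | Oc1cc(O)c(Oc2cc(O)c(Oc3cc(O)c(Br)c(O)c3)c(O)c2)c(O)c1 | target

## Step count and risk

Total: 6 steps. Longest linear sequence: 5 steps (steps 1, 2, 3, 5, 6); step 4 is a one-step branch that supplies ring C.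

**Step 3 (key step, proposed new method).**
- Most likely failure: the ynol ether inserts into the Cr=C bond without CO loss and the reaction stalls at a donor-stabilised dienylcarbene that does not insert CO. Alternatively the electron-rich alkyne is consumed by oligomerisation before the push–pull complex 8 has lost CO. Wrong alkyne orientation is less likely, because steric and electronic preferences agree.
- Fallback (known chemistry, gives up the ring construction), from 6 to 16: nucleophilic aromatic substitution of 6 on purchasable 4-fluoro-2,6-dimethoxybenzaldehyde (K2CO3, DMF, 100 °C) gives 2,6-dimethoxy-4-(2,4,6-trimethoxyphenoxy)benzaldehyde F1. Dakin-type Baeyer–Villiger oxidation (mCPBA, CH2Cl2; then aq. NaOH, MeOH) gives 2,6-dimethoxy-4-(2,4,6-trimethoxyphenoxy)phenol F2, the dimethyl analogue of 11. Coupling with 14 under the conditions of step 5 gives 2-bromo-5-[2,6-dimethoxy-4-(2,4,6-trimethoxyphenoxy)phenoxy]-1,3-dimethoxybenzene F3, and BBr3 as in step 6 comes back to the route at 16.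

**Step 2.**
- Most likely failure: acyl transfer. The hindered phenol attacks the acetyl carbon of 7 instead of the carbene carbon and returns the acylate, or it adds at the β-carbon of the ethoxyvinyl group with loss of ethanol.
- Fallback, from 6 to 16: the A–B ether is formed by copper catalysis on a preformed ring B, which does not require the phenol to attack a crowded carbon electrophile. Ullmann coupling of 6 (CuI, picolinic acid, K3PO4, DMSO, 100 °C) with 2-(benzyloxy)-5-bromo-1,3-dimethoxybenzene F4 (from purchasable 4-bromo-2,6-dimethoxyphenol, BnBr, K2CO3, DMF) gives 2-[4-(benzyloxy)-3,5-dimethoxyphenoxy]-1,3,5-trimethoxybenzene F5. Hydrogenolysis (H2, Pd/C, EtOAc; no aryl halide is present at this stage) gives 2,6-dimethoxy-4-(2,4,6-trimethoxyphenoxy)phenol F2. Coupling with 14 as in step 5 gives the heptamethyl ether 2-bromo-5-[2,6-dimethoxy-4-(2,4,6-trimethoxyphenoxy)phenoxy]-1,3-dimethoxybenzene F3, and BBr3 comes back to the route at 16.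

**Step 5.**
- Most likely failure: slow C–O bond formation at copper for a phenoxide with two ortho ethoxy groups, so that reduction of the C–I bond of 14 and thermal degradation of the electron-rich phenoxide in DMSO take over.
- Fallback, from 14 to 15: metal-free arylation with a diaryliodonium salt near room temperature. Oxidation of 14 with mCPBA and TsOH·H2O in MeCN, followed by 1,3,5-trimethoxybenzene, gives (4-bromo-3,5-dimethoxyphenyl)(2,4,6-trimethoxyphenyl)iodonium tosylate F6, in which the trimethoxyphenyl group is the ligand that is not transferred. Phenol 11 with K2CO3 and F6 in toluene/THF (rt to 50 °C) comes back to the route at 15.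

**Step 6.**
- Most likely failure: incomplete dealkylation (the ethyl ethers ortho to the B–C ether oxygen are the slowest), combined with oxidative loss of the free heptaphenol during chromatographic separation from partly alkylated material.
- Fallback, from 15 to 16: derivatise, purify, release. The crude product of the BBr3 treatment of 15 is peracetylated (Ac2O, pyridine) to the heptaacetate 2-[4-(3,5-diacetoxy-4-bromophenoxy)-3,5-diacetoxyphenoxy]benzene-1,3,5-triyl triacetate F7, which is stable to air and silica and separable from under-deprotected material. Acid-catalysed methanolysis (HCl in MeOH, argon, rt) comes back to the route at 16 with only volatile by-products.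

## Further compounds

F1 | step 3 | 2,6-dimethoxy-4-(2,4,6-trimethoxyphenoxy)benzaldehyde | COc1cc(Oc2c(OC)cc(OC)cc2OC)cc(OC)c1C=O
F2 | step 3 | 2,6-dimethoxy-4-(2,4,6-trimethoxyphenoxy)phenol | COc1cc(Oc2c(OC)cc(OC)cc2OC)cc(OC)c1O
F3 | step 3 | 2-bromo-5-[2,6-dimethoxy-4-(2,4,6-trimethoxyphenoxy)phenoxy]-1,3-dimethoxybenzene | COc1cc(Oc2c(OC)cc(OC)cc2OC)cc(OC)c1Oc1cc(OC)c(Br)c(OC)c1
F4 | step 2 | 2-(benzyloxy)-5-bromo-1,3-dimethoxybenzene | COc1cc(Br)cc(OC)c1OCc1ccccc1
F5 | step 2 | 2-[4-(benzyloxy)-3,5-dimethoxyphenoxy]-1,3,5-trimethoxybenzene | COc1cc(Oc2c(OC)cc(OC)cc2OC)cc(OC)c1OCc1ccccc1
F6 | step 5 | (4-bromo-3,5-dimethoxyphenyl)(2,4,6-trimethoxyphenyl)iodonium tosylate | COc1cc([I+]c2c(OC)cc(OC)cc2OC)cc(OC)c1Br.Cc1ccc(cc1)S(=O)(=O)[O-]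
F7 | step 6 | 2-[4-(3,5-diacetoxy-4-bromophenoxy)-3,5-diacetoxyphenoxy]benzene-1,3,5-triyl triacetate | CC(=O)Oc1cc(OC(C)=O)c(Oc2cc(OC(C)=O)c(Oc3cc(OC(C)=O)c(Br)c(OC(C)=O)c3)c(OC(C)=O)c2)c(OC(C)=O)c1
A1 | alternative 1 | 2-[4-(4-bromo-3,5-dimethoxyphenoxy)-3,5-dimethoxyphenoxy]benzene-1,3,5-tricarbaldehyde | O=Cc1cc(C=O)c(Oc2cc(OC)c(Oc3cc(OC)c(Br)c(OC)c3)c(OC)c2)c(C=O)c1
A2 | alternative 1 | 2-[4-(4-bromo-3,5-dimethoxyphenoxy)-3,5-dimethoxyphenoxy]benzene-1,3,5-triyl triformate | O=COc1cc(OC=O)c(Oc2cc(OC)c(Oc3cc(OC)c(Br)c(OC)c3)c(OC)c2)c(OC=O)c1
A3 | alternative 1 | 4-(4-bromo-3,5-dimethoxyphenoxy)-3,5-dimethoxyphenol | COc1cc(O)cc(OC)c1Oc1cc(OC)c(Br)c(OC)c1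
A4 | alternative 1 | 2-fluorobenzene-1,3,5-tricarbaldehyde | O=Cc1cc(C=O)c(F)c(C=O)c1
A5 | alternative 2 | dimethyl 2-[4-(4-bromo-3,5-dimethoxyphenoxy)-3,5-dimethoxyphenoxy]-3,5-dioxoheptanedioate (racemic) | COC(=O)CC(=O)CC(=O)C(Oc1cc(OC)c(Oc2cc(OC)c(Br)c(OC)c2)c(OC)c1)C(=O)OC
A6 | alternative 2 | methyl 3-[4-(4-bromo-3,5-dimethoxyphenoxy)-3,5-dimethoxyphenoxy]-2,4,6-trihydroxybenzoate | COC(=O)c1c(O)cc(O)c(Oc2cc(OC)c(Oc3cc(OC)c(Br)c(OC)c3)c(OC)c2)c1O
A7 | alternative 3 | 4-(4-bromo-3,5-dimethoxyphenoxy)-3-ethoxycyclobut-2-en-1-one (racemic) | CCOC1=CC(=O)C1Oc1cc(OC)c(Br)c(OC)c1
A8 | alternative 3 | 2-(ethynyloxy)-1,3,5-trimethoxybenzene | C#COc1c(OC)cc(OC)cc1OC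
A9 | alternative 3 | 2-(4-bromo-3,5-dimethoxyphenoxy)-3-ethoxy-5-(2,4,6-trimethoxyphenoxy)phenol | CCOc1cc(Oc2c(OC)cc(OC)cc2OC)cc(O)c1Oc1cc(OC)c(Br)c(OC)c1
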